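**Retrosynthetic overview**
1. Locants: ring C1 (CH bearing the chain), C2 (CHMe), C3 (CMeOH), C4 (CHOAc), C5 (CMeOH), C6 (CHOH). Chain carbons C7–C12 run from the ring to the pyrone.
2. Feature used: cutting C9=C10 (HWE with allylic phosphonate 28, which carries C10–C12 and the 2-methoxy-3,5-dimethyl-4-pyrone ring) leaves ring carbon C1 as the γ-carbon of the C7=C8(Me)–C9 enal. Its ring neighbour C6 is a carbinol on quaternary C5, so its aldehyde form has no α-hydrogen. This is a vinylogous aldol retron.
3. Key disconnection C1–C6: cyclohexane 15 ⇒ open-chain C9-enal/C6-aldehyde 13, with C2–C5 set and the C4 acetate in place.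
4. 13 ⇒ tiglic aldehyde + isopropenylMgBr (C2–C6). Sharpless kinetic resolution sets C2/C3/C4, osmylation sets C5, allyl-copper opening inverts C2 and adds C1/C7, and cross-metathesis with methacrolein adds C8/C9. The allyl group enters only after the isopropenyl alkene has been consumed, because a compound holding both is an octa-1,7-diene that would ring-close on ruthenium instead of cross-coupling.
5. Ring order: the cyclohexane closes in step 10 on the main line and the pyrone in step 15 on the side line (triketide lactonisation). Both exist before the union in step 20.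

Key step: step 10

Remark on configuration: in these locants the given SMILES reads (1R,2S,3R,4R,5S,6S). The four ring oxygens lie on one face, and the C1 chain and the C2 methyl lie on the other. All three chain alkenes are E.

**Main line**

Step 1
Reactants: 1 (E)-2-methylbut-2-enal (tiglic aldehyde); 2 isopropenylmagnesium bromide
Product: 3 rac-(E)-2,4-dimethylhexa-1,4-dien-3-ol
Conditions: THF, −78 → 0 °C; aq. NH4Cl
Reagents that add atoms: none
Why: Grignard 1,2-addition to the enal gives the bis-allylic alcohol (C2–C6 with three of the four methyl groups) as a racemate, and C4 is sorted out in step 2.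

Step 2
Reactants: 3 rac-(E)-2,4-dimethylhexa-1,4-dien-3-ol
Product: 4 (1S)-1-[(2S,3S)-2,3-dimethyloxiran-2-yl]-2-methylprop-2-en-1-ol
Conditions: Ti(OiPr)4 (0.15 equiv), L-(+)-DIPT (0.18 equiv), TBHP (0.45 equiv), 4 Å MS, CH2Cl2, −20 °C
Reagents that add atoms: tert-butyl hydroperoxide CC(C)(C)OO
Why: Sharpless kinetic resolution, in which L-(+)-tartrate epoxidises the (S)-alcohol much faster than the (R)-alcohol, at its more nucleophilic trisubstituted alkene, on the face that gives the (2S,3S)-oxirane and with the usual anti (erythro) relation to the carbinol, so that C3, C4 and the oxirane centre C2 are fixed at once while unreacted (R)-3 is removed by chromatography.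

Step 3
Reactants: 4 epoxy allylic alcohol
Product: 5 (2S,3S)-3-[(2S,3S)-2,3-dimethyloxiran-2-yl]-2-methylpropane-1,2,3-triol
Conditions: OsO4 (2 mol %), NMO, acetone–H2O, 0 °C → rt
Reagents that add atoms: N-methylmorpholine N-oxide C[N+]1([O-])CCOCC1; water O
Why: Upjohn dihydroxylation of the only alkene, in which the reactive rotamer has C4–H next to the C5 methyl (least A(1,2) strain), C4–OH inside and the bulky oxiranyl group anti to OsO4, so the new C5–OH ends up anti to C4–OH, in line with the empirical anti rule for osmylation of allylic alcohols, and this is the required C5 centre.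

Step 4
Reactants: 5 epoxy triol
Product: 6 (1S,2S)-1-[(2S,3S)-2,3-dimethyloxiran-2-yl]-2-methyl-3-(triethylsilyloxy)propane-1,2-diol
Conditions: TESCl (1.05 equiv), imidazole, CH2Cl2, −20 °C
Reagents that add atoms: chlorotriethylsilane CC[Si](Cl)(CC)CC
Why: Sterically selective silyl ether formation reaches only the primary C6–OH, which marks C6 for the later oxidation and keeps O6 from attacking the oxirane in step 5.

Step 5
Reactants: 6 C6 silyl ether; 7 allylmagnesium bromide
Product: 8 (2S,3R,4R,5S)-2,4,5-trimethyl-1-(triethylsilyloxy)oct-7-ene-2,3,4-triol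
Conditions: 7 (5 equiv), CuI (0.3 equiv), THF–Et2O, −40 → 0 °C; aq. NH4Cl
Reagents that add atoms: none
Why: Copper-catalysed SN2 opening of the trisubstituted 2,3-epoxy alcohol, in which C3 is fully substituted so the allyl group enters at C2 opposite to oxygen, inverting C2 to the required configuration and freeing the C3 tertiary alcohol with retention (two further equivalents of 7 are spent on the two hydroxyl groups).

Step 6
Reactants: 8 triol
Product: 9 (2S,3R,4R,5S)-2,4-dihydroxy-2,4,5-trimethyl-1-(triethylsilyloxy)oct-7-en-3-yl acetate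
Conditions: Ac2O, DMAP (0.2 equiv), pyridine, CH2Cl2, rt
Reagents that add atoms: acetic anhydride CC(=O)OC(C)=O
Why: DMAP-catalysed acylation picks the single secondary alcohol (C4) over the two tertiary ones, the acetate has no driving force to move to a tertiary oxygen, and no stereocentre is touched.

Step 7
Reactants: 9 C4 acetate
Product: 10 (2S,3R,4R,5S)-2,4,5-trimethyl-1,2,4-tris(triethylsilyloxy)oct-7-en-3-yl acetate
Conditions: TESOTf (3 equiv), 2,6-lutidine, CH2Cl2, −78 → 0 °C
Reagents that add atoms: triethylsilyl triflate CC[Si](CC)(CC)OS(=O)(=O)C(F)(F)F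
Why: Silyl triflate with 2,6-lutidine is the standard silylation of tertiary alcohols, and it is run here before any aldehyde is present.

Step 8
Reactants: 10 tris-silyl ether; 11 methacrolein
Product: 12 (2S,3R,4R,5S,7E)-2,4,5,8-tetramethyl-9-oxo-1,2,4-tris(triethylsilyloxy)non-7-en-3-yl acetate
Conditions: Hoveyda–Grubbs II (5 mol %), 11 (10 equiv), CH2Cl2, 40 °C
Reagents that add atoms: none
Why: Olefin cross-metathesis of a terminal alkene with excess methacrolein, in which 10 has no second alkene so ring closure cannot compete and the trisubstituted enal should form as the E isomer.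

Step 9
Reactants: 12 enal
Product: 13 (2R,3R,4R,5S,7E)-2,4,5,8-tetramethyl-1,9-dioxo-2,4-bis(triethylsilyloxy)non-7-en-3-yl acetate
Conditions: (COCl)2, DMSO, CH2Cl2, −78 → −40 °C; Et3N, −78 °C → rt
Reagents that add atoms: none
Why: Under Swern conditions a primary triethylsilyl ether is cleaved and oxidised to the aldehyde in one operation while tertiary silyl ethers, acetate and enal remain, and the new C6 aldehyde cannot epimerise because C5 is quaternary.

Step 10
Reactants: 13 C9-enal C6-aldehyde
Product: 15 (E)-3-[(1R,2S,3R,4R,5S,6S)-4-acetoxy-6-hydroxy-2,3,5-trimethyl-3,5-bis(triethylsilyloxy)cyclohexyl]-2-methylprop-2-enal (route locants), via dienamine 14 (not isolated)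
Conditions: 9-amino-9-deoxy-epi-quinine or 9-amino-9-deoxy-epi-quinidine (20 mol %; the matched pseudoenantiomer, found in a two-run screen), PhCO2H (40 mol %), toluene (0.02 M), 40 °C
Reagents that add atoms: none
Why: The bulky primary amine condenses only with the unhindered C9 enal, benzoate removes a C1 proton from the iminium ion, the γ-carbon C1 of dienamine 14 adds to the acid-activated C6 aldehyde, and hydrolysis of the conjugated iminium ion releases the catalyst and the E enal (s-trans dienamine). The closest known reaction types are γ-functionalisation of α-branched enals by cinchona primary-amine dienamine catalysis, intramolecular vinylogous aldol reactions of enals, and amine-catalysed 6-enolexo aldolisation of dialdehydes. The cyclohexane closes in the 6-(enolexo)-exo-trig mode; bond formation through C8 is ruled out because it would need an eight-membered ring and a new quaternary carbon, and the two aldehydes cannot exchange roles because C5 carries no hydrogen. C1 is controlled by the chair that holds C3-Me, C4-OAc and C5-Me equatorial, whose two axial silyloxy groups close the axial site at C1 so that the dienamine chain lies equatorial. C6 is controlled by the axial C2 methyl, which forbids an axial C6 oxygen (1,3-diaxial contact), so the carbonyl oxygen turns equatorial and the trans C1/C6 pair results, and because the addition is reversible the same isomer is also favoured at equilibrium. Vinylogous dehydration is held back because A(1,3) strain with the C8 methyl keeps the C1–H bond of 15 in the plane of the enal, where it overlaps poorly with the π system and is slow to be removed.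

Step 11
Reactants: 15 cyclohexane enal
Product: 16 C6 triethylsilyl ether of 15 (configuration unchanged)
Conditions: TESOTf, 2,6-lutidine, CH2Cl2, −78 °C
Reagents that add atoms: triethylsilyl triflate CC[Si](CC)(CC)OS(=O)(=O)C(F)(F)F
Why: Silylation of the secondary C6–OH removes the only acidic proton, so no alkoxide able to start a retro-aldol cleavage of C1–C6 can form in the basic olefination.

**Side line (phosphonate)**

Step 12
Reactants: 17 (tert-butyldimethylsilyloxy)acetaldehyde; 18 2-(triphenylphosphoranylidene)propanal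
Product: 19 (E)-4-(tert-butyldimethylsilyloxy)-2-methylbut-2-enal
Conditions: toluene, 90 °C
Reagents that add atoms: none
Why: Wittig reaction of a stabilised ylide, which should give the E trisubstituted enal holding C10–C12 and the C12 methyl.

Step 13
Reactants: 19 silyloxy enal; 20 methyl 2-methyl-3-oxopentanoate
Product: 22 methyl (6E)-8-(tert-butyldimethylsilyloxy)-5-hydroxy-2,4,6-trimethyl-3-oxooct-6-enoate (diastereomer mixture), via dilithio dianion 21 (not isolated)
Conditions: 20, LDA (2.1 equiv), THF, 0 °C; then 19, −78 °C; aq. NH4Cl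
Reagents that add atoms: none
Why: Aldol addition of the β-keto ester dianion through its more reactive γ-carbon to the aldehyde, where the new sp3 centres do not matter because all become sp2 in steps 14 and 15.

Step 14
Reactants: 22 aldol adduct
Product: 23 methyl (6E)-8-(tert-butyldimethylsilyloxy)-2,4,6-trimethyl-3,5-dioxooct-6-enoate
Conditions: Dess–Martin periodinane, CH2Cl2, rt
Reagents that add atoms: none
Why: Dess–Martin oxidation of the allylic alcohol under near-neutral conditions gives the 3,5-diketo ester without touching the silyl ether or the alkene geometry.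

Step 15
Reactants: 23 diketo ester
Product: 24 6-[(E)-4-(tert-butyldimethylsilyloxy)but-2-en-2-yl]-4-hydroxy-3,5-dimethyl-2H-pyran-2-one
Conditions: DBU, toluene, 80 °C
Reagents that add atoms: none
Why: Base-mediated lactonisation of the triketide, in which the C5 enol oxygen attacks the methyl ester (6-exo-trig) and tautomerisation gives the 4-hydroxy-2-pyrone.

Step 16
Reactants: 24 hydroxy-2-pyrone
Product: 25 2-[(E)-4-(tert-butyldimethylsilyloxy)but-2-en-2-yl]-6-methoxy-3,5-dimethyl-4H-pyran-4-one
Conditions: MeOTf, CH2Cl2, rt; aq. NaHCO3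
Reagents that add atoms: methyl triflate COS(=O)(=O)C(F)(F)F
Why: O-methylation of the neutral hydroxypyrone with a hard methylating agent occurs at its most basic oxygen, the lactone carbonyl, and proton loss at the basic work-up leaves the 2-methoxy-4-pyrone rather than the 4-methoxy-2-pyrone.

Step 17
Reactants: 25 silyl ether
Product: 26 2-[(E)-4-hydroxybut-2-en-2-yl]-6-methoxy-3,5-dimethyl-4H-pyran-4-one
Conditions: HF·pyridine, THF, 0 °C
Reagents that add atoms: none
Why: Fluoride-driven cleavage of the primary silyl ether under weakly acidic conditions that the methoxypyrone tolerates.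

Step 18
Reactants: 26 allylic alcohol
Product: 27 2-[(E)-4-bromobut-2-en-2-yl]-6-methoxy-3,5-dimethyl-4H-pyran-4-one
Conditions: CBr4, PPh3, CH2Cl2, 0 °C
Reagents that add atoms: carbon tetrabromide BrC(Br)(Br)Br
Why: Appel reaction, an SN2 displacement at the activated primary allylic carbon without allylic shift or loss of the E geometry.

Step 19
Reactants: 27 allylic bromide
Product: 28 diethyl [(E)-3-(6-methoxy-3,5-dimethyl-4-oxo-4H-pyran-2-yl)but-2-en-1-yl]phosphonate
Conditions: P(OEt)3, toluene, 110 °C
Reagents that add atoms: triethyl phosphite CCOP(OCC)OCC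
Why: Michaelis–Arbuzov reaction of a primary allylic bromide with triethyl phosphite.

**Union and end game**

Step 20
Reactants: 16 silylated cyclohexane enal; 28 allylic phosphonate
Product: 30 3,5,6-tris-O-triethylsilyl amaurone A, via lithiated phosphonate 29 (not isolated)
Conditions: 28 (1.2 equiv), LiHMDS (1.15 equiv), THF, −78 °C; then 16, −78 → 0 °C, dark
Reagents that add atoms: none
Why: Horner–Wadsworth–Emmons olefination, in which the anion delocalised into the pyrone carbonyl reacts at its α-carbon C10 with the C9 aldehyde and the reversible addition should funnel to the E C9=C10 alkene, while the existing E alkenes, the acetate and all ring centres stay untouched.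

Step 21
Reactants: 30 protected amaurone A
Product: 31 amaurone A
Conditions: HF·pyridine, pyridine, THF, 0 °C → rt, dark
Reagents that add atoms: none
Why: Fluoride cleavage of the three triethylsilyl ethers in a buffered, weakly acidic medium, which avoids the alkoxides that would cause acetate migration or retro-aldol cleavage.

**Compound list**
1 | (E)-2-methylbut-2-enal | C/C=C(C)/C=O | starting material
2 | isopropenylmagnesium bromide | CC(=C)[Mg]Br | starting material
3 | rac-(E)-2,4-dimethylhexa-1,4-dien-3-ol | C/C=C(C)/C(O)C(C)=C | intermediate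
4 | (1S)-1-[(2S,3S)-2,3-dimethyloxiran-2-yl]-2-methylprop-2-en-1-ol | C[C@@H]1O[C@@]1(C)[C@@H](O)C(C)=C | intermediate
5 | (2S,3S)-3-[(2S,3S)-2,3-dimethyloxiran-2-yl]-2-methylpropane-1,2,3-triol | C[C@@H]1O[C@@]1(C)[C@@H](O)[C@@](C)(O)CO | intermediate
6 | C6 triethylsilyl ether of 5 | C[C@@H]1O[C@@]1(C)[C@@H](O)[C@@](C)(O)CO[Si](CC)(CC)CC | intermediate
7 | allylmagnesium bromide | C=CC[Mg]Br | starting material
8 | (2S,3R,4R,5S)-2,4,5-trimethyl-1-(triethylsilyloxy)oct-7-ene-2,3,4-triol | C=CC[C@H](C)[C@@](C)(O)[C@@H](O)[C@@](C)(O)CO[Si](CC)(CC)CC | intermediate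
9 | C4 acetate of 8 | C=CC[C@H](C)[C@@](C)(O)[C@@H](OC(C)=O)[C@@](C)(O)CO[Si](CC)(CC)CC | intermediate
10 | C3,C5,C6 tris-triethylsilyl ether, C4 acetate | C=CC[C@H](C)[C@@](C)(O[Si](CC)(CC)CC)[C@@H](OC(C)=O)[C@@](C)(O[Si](CC)(CC)CC)CO[Si](CC)(CC)CC | intermediate
11 | methacrolein | CC(=C)C=O | starting material
12 | (E)-C9 enal with C6 silyl ether | O=C/C(C)=C/C[C@H](C)[C@@](C)(O[Si](CC)(CC)CC)[C@@H](OC(C)=O)[C@@](C)(O[Si](CC)(CC)CC)CO[Si](CC)(CC)CC | intermediate
13 | open-chain C9-enal C6-aldehyde (key-step precursor) | O=C/C(C)=C/C[C@H](C)[C@@](C)(O[Si](CC)(CC)CC)[C@@H](OC(C)=O)[C@@](C)(O[Si](CC)(CC)CC)C=O | intermediate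
14 | (1E,3E)-dienamine of 13 with the cinchona primary amine (catalyst stereochemistry not shown) | COC1=CC2=C(C=CN=C2C=C1)C(C3CC4CCN3CC4C=C)N/C=C(C)/C=C/[C@H](C)[C@@](C)(O[Si](CC)(CC)CC)[C@@H](OC(C)=O)[C@@](C)(O[Si](CC)(CC)CC)C=O | intermediate
15 | cyclohexane enal with free C6–OH (key-step product) | O=C/C(C)=C/[C@@H]1[C@H](C)[C@@](C)(O[Si](CC)(CC)CC)[C@@H](OC(C)=O)[C@@](C)(O[Si](CC)(CC)CC)[C@H]1O | intermediate
16 | C6 triethylsilyl ether of 15 | O=C/C(C)=C/[C@@H]1[C@H](C)[C@@](C)(O[Si](CC)(CC)CC)[C@@H](OC(C)=O)[C@@](C)(O[Si](CC)(CC)CC)[C@H]1O[Si](CC)(CC)CC | intermediate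
17 | (tert-butyldimethylsilyloxy)acetaldehyde | O=CCO[Si](C)(C)C(C)(C)C | starting material
18 | 2-(triphenylphosphoranylidene)propanal | CC(C=O)=P(c1ccccc1)(c1ccccc1)c1ccccc1 | starting material
19 | (E)-4-(tert-butyldimethylsilyloxy)-2-methylbut-2-enal | O=C/C(C)=C/CO[Si](C)(C)C(C)(C)C | intermediate
20 | methyl 2-methyl-3-oxopentanoate | CCC(=O)C(C)C(=O)OC | starting material
21 | dilithio dianion of 20 | [Li+].[Li+].COC([O-])=C(C)C([O-])=CC | intermediate
22 | methyl (6E)-8-(tert-butyldimethylsilyloxy)-5-hydroxy-2,4,6-trimethyl-3-oxooct-6-enoate | COC(=O)C(C)C(=O)C(C)C(O)/C(C)=C/CO[Si](C)(C)C(C)(C)C | intermediate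
23 | methyl (6E)-8-(tert-butyldimethylsilyloxy)-2,4,6-trimethyl-3,5-dioxooct-6-enoate | COC(=O)C(C)C(=O)C(C)C(=O)/C(C)=C/CO[Si](C)(C)C(C)(C)C | intermediate
24 | 6-[(E)-4-(tert-butyldimethylsilyloxy)but-2-en-2-yl]-4-hydroxy-3,5-dimethyl-2H-pyran-2-one | Cc1c(O)c(C)c(/C(C)=C/CO[Si](C)(C)C(C)(C)C)oc1=O | intermediate
25 | 2-[(E)-4-(tert-butyldimethylsilyloxy)but-2-en-2-yl]-6-methoxy-3,5-dimethyl-4H-pyran-4-one | COc1oc(/C(C)=C/CO[Si](C)(C)C(C)(C)C)c(C)c(=O)c1C | intermediate
26 | 2-[(E)-4-hydroxybut-2-en-2-yl]-6-methoxy-3,5-dimethyl-4H-pyran-4-one | COc1oc(/C(C)=C/CO)c(C)c(=O)c1C | intermediate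
27 | 2-[(E)-4-bromobut-2-en-2-yl]-6-methoxy-3,5-dimethyl-4H-pyran-4-one | COc1oc(/C(C)=C/CBr)c(C)c(=O)c1C | intermediate
28 | diethyl [(E)-3-(6-methoxy-3,5-dimethyl-4-oxo-4H-pyran-2-yl)but-2-en-1-yl]phosphonate | CCOP(=O)(C/C=C(C)/c1oc(OC)c(C)c(=O)c1C)OCC | intermediate
29 | lithiated phosphonate | [Li+].CCOP(=O)([CH-]/C=C(C)/c1oc(OC)c(C)c(=O)c1C)OCC | intermediate
30 | 3,5,6-tris-O-triethylsilyl amaurone A | COc1oc(/C(C)=C/C=C/C(C)=C/[C@@H]2[C@H](C)[C@@](C)(O[Si](CC)(CC)CC)[C@@H](OC(C)=O)[C@@](C)(O[Si](CC)(CC)CC)[C@H]2O[Si](CC)(CC)CC)c(C)c(=O)c1C | intermediate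
31 | amaurone A | COc1oc(/C(C)=C/C=C/C(C)=C/[C@@H]2[C@H](C)[C@@](C)(O)[C@@H](OC(C)=O)[C@@](C)(O)[C@H]2O)c(C)c(=O)c1C | target

**Totals**
Total step count: 21. Longest linear sequence: 13 (steps 1–11, 20, 21).

**Steps most likely to fail**

Step 10.
- What may go wrong: slow closure onto the neopentylic aldehyde, reversal of the aldol at equilibrium, leakage through the ring-flipped chair (loss of diastereoselectivity), or vinylogous dehydration on long exposure to amine and acid.
- Fallback, from 13 back to 15: TESOTf and Et3N (CH2Cl2, −78 → 0 °C) convert the enal of 13 into the triethylsilyl dienol ether F1. The C6 aldehyde has no α-hydrogen and stays as it is. BF3·OEt2 (CH2Cl2, −78 °C) then triggers an intramolecular vinylogous Mukaiyama aldol reaction through the same C1–C6 bond and the same chair. This addition is irreversible at low temperature and needs no amine, and aqueous work-up gives 15.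

Step 3.
- What may go wrong: poor facial selectivity of the osmylation at the 1,1-disubstituted alkene.
- Fallback, from 4 back to 5: hydroxyl-directed epoxidation (VO(acac)2 cat., TBHP, CH2Cl2, 0 °C) is strongly anti-selective for 2-substituted allylic alcohols because of A(1,2) strain, and should give the bis-epoxy alcohol F2. Cesium benzoate with benzoic acid in DMF opens the unsubstituted C6 terminus by SN2 to the C6 benzoate F3. The C5–O bond is untouched in this opening, and the methyl-bearing oxirane is far slower. K2CO3 in MeOH at 0 °C then removes the benzoate and gives 5.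

Step 20.
- What may go wrong: low reactivity of the strongly stabilised phosphonate anion towards the hindered α-branched enal, and incomplete E selectivity at C9=C10.
- Fallback, from 27 back to 30: bromide 27 is treated with 1-phenyl-1H-tetrazole-5-thiol and Et3N (THF) to give the tetrazolyl sulfide F4. Oxidation with ammonium molybdate and H2O2 (EtOH) gives the tetrazolyl sulfone F5. A Julia–Kocienski olefination follows, with KHMDS added to a mixture of F5 and 16 in THF at −78 °C, so that the more reactive sulfonyl carbanion adds irreversibly in the cold. This gives 30.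

**Further compounds**
F1 | step 10 | (1E,3E)-triethylsilyl dienol ether of 13 | CC[Si](CC)(CC)O/C=C(C)/C=C/[C@H](C)[C@@](C)(O[Si](CC)(CC)CC)[C@@H](OC(C)=O)[C@@](C)(O[Si](CC)(CC)CC)C=O
F2 | step 3 | anti,anti bis-epoxy alcohol (C2–C3 and C5–C6 oxiranes, C4–OH) | C[C@@H]1O[C@@]1(C)[C@@H](O)[C@]1(C)CO1
F3 | step 3 | C6 benzoate of 5 | C[C@@H]1O[C@@]1(C)[C@@H](O)[C@@](C)(O)COC(=O)c1ccccc1
F4 | step 20 | 2-methoxy-3,5-dimethyl-6-[(E)-4-(1-phenyl-1H-tetrazol-5-ylsulfanyl)but-2-en-2-yl]-4H-pyran-4-one | COc1oc(/C(C)=C/CSc2nnnn2-c2ccccc2)c(C)c(=O)c1C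
F5 | step 20 | 2-methoxy-3,5-dimethyl-6-[(E)-4-(1-phenyl-1H-tetrazol-5-ylsulfonyl)but-2-en-2-yl]-4H-pyran-4-one | COc1oc(/C(C)=C/CS(=O)(=O)c2nnnn2-c2ccccc2)c(C)c(=O)c1C
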